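**Assumptions (one line each).** (S)-(+)-linalool (coriandrol) is bought in high ee; sulfone 5 is expected to be crystalline, so ee/dr can be upgraded by recrystallisation if needed. The target is taken as drawn: ring (1S,2S) with OH trans to the side chain, all-E chain.

## Retrosynthetic overview

1. Target 10 ⇐ ring sulfone 5 (carbanion at the ring-CH2) + (2E,6E,10E)-12-bromofarnesyl acetate 8, forming C12–C13, then removal of sulfone and acetate.
2. 5 ⇐ exocyclic vinyl sulfone 4 by hydroxyl-directed hydrogenation; this sets the ring CH from the carbinol centre.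
3. 4 ⇐ acyclic dienyl sulfone 3 by a light-driven Co–H radical cycloisomerisation; this forms the only ring (CMe2–CH bond).
4. 3 ⇐ (S)-linalool 1 via the alkenyl boronate 2. The sulfone polarises the vinyl group so closure occurs 6-exo at the internal carbon (a plain linalyl vinyl group is expected to close 7-endo), and later serves as the carbanion handle.
5. 8 ⇐ (2E,6E)-farnesyl acetate 6 by SeO2 oxidation and bromination.

## Route

**Step 1**
Reactants: 1, (S)-(+)-linalool
Product: 2, (S,E)-3,7-dimethyl-1-(pinacolboryl)octa-1,6-dien-3-ol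
Conditions: B2pin2, trans-[RhCl(CO)(PPh3)2] (3 mol%), toluene/MeCN 3:1, 80 °C; aq. NH4Cl work-up
Reagents that add atoms: bis(pinacolato)diboron, CC1(C)OB(OC1(C)C)B2OC(C)(C)C(C)(C)O2
Why: Rh-catalysed dehydrogenative borylation (boryl insertion/β-H elimination) acts only on the monosubstituted vinyl group and gives the E-alkenyl boronate; the trisubstituted alkene and the carbinol stereocentre are untouched.

**Step 2**
Reactants: 2
Product: 3, (S,E)-3,7-dimethyl-1-(phenylsulfonyl)octa-1,6-dien-3-ol
Conditions: PhSO2Na, Cu(OAc)2, 1,10-phenanthroline, K2CO3, 4 Å MS, DMSO/CH2Cl2, O2, 40 °C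
Reagents that add atoms: sodium benzenesulfinate, [Na+].[O-]S(=O)c1ccccc1
Why: Chan–Lam-type Cu(II) oxidative C–S coupling of an alkenylboron with a sulfinate proceeds with retention of E geometry and tolerates the free tertiary alcohol.

**Step 3 (key step)**
Reactants: 3
Product: 4, (S)-1,3,3-trimethyl-2-[(phenylsulfonyl)methylidene]cyclohexan-1-ol (E/Z mixture, inconsequential)
Conditions: Co(salen) [salen = N,N′-bis(3,5-di-tert-butylsalicylidene)ethylenediamine, achiral] (5 mol%), 4CzIPN (2 mol%), collidinium triflate (20 mol%), iPr2NEt (10 mol%), MeCN (0.02 M), 450 nm LEDs, 25 °C, Ar; no stoichiometric reductant or oxidant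
Reagents that add atoms: none (isomerisation)
Why: Proposed new method: a photochemically generated Co(III)–H (photoreduction of Co(II) to Co(I), then protonation) transfers H• Markovnikov to the trisubstituted alkene; the resulting tertiary radical adds 6-exo to the β-carbon of the vinyl sulfone (Giese polarity overrides the 7-endo mode), and Co(II) removes the only β-hydrogen of the α-sulfonyl radical to give the exocyclic vinyl sulfone and regenerate Co–H. No new stereocentre is formed and the carbinol centre is untouched. Closest known chemistry is thermal Co(salen)/silane or Co/H2 MHAT radical cycloisomerisation of dienes, plus photoredox generation of Co–H for alkene hydrofunctionalisation. Omitting an external oxidant avoids radical-polar crossover to the tetrahydropyran.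

**Step 4**
Reactants: 4
Product: 5, (1S,2S)-1,3,3-trimethyl-2-[(phenylsulfonyl)methyl]cyclohexan-1-ol
Conditions: [Ir(cod)(PCy3)(py)]BArF (5 mol%), H2 (10 atm), CH2Cl2, 25 °C; recrystallise
Reagents that add atoms: none (H2 only)
Why: Hydroxyl-directed hydrogenation (Crabtree/Stork): Ir binds the tertiary OH and delivers H2 to the alkene face syn to it, so the new ring C–H is cis to OH and CH2SO2Ph is trans (2S); both E and Z isomers of 4 converge.

**Step 5**
Reactants: 6, (2E,6E)-farnesyl acetate
Product: 7, (2E,6E,10E)-12-hydroxy-3,7,11-trimethyldodeca-2,6,10-trien-1-yl acetate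
Conditions: SeO2 (0.5 equiv), t-BuOOH, salicylic acid (cat.), CH2Cl2, 0 °C to rt; then NaBH4, MeOH, −10 °C
Reagents that add atoms: SeO2, O=[Se]=O, with t-BuOOH, CC(C)(C)OO (one O)
Why: Sharpless–Umbreit allylic oxidation (ene/[2,3]) is selective for the E-methyl of the terminal trisubstituted alkene; the borohydride work-up returns over-oxidised enal to the alcohol.

**Step 6**
Reactants: 7
Product: 8, (2E,6E,10E)-12-bromo-3,7,11-trimethyldodeca-2,6,10-trien-1-yl acetate
Conditions: CBr4, PPh3, CH2Cl2, −20 °C
Reagents that add atoms: carbon tetrabromide, BrC(Br)(Br)Br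
Why: Appel bromination of the primary allylic alcohol is SN2, without allylic transposition or E/Z loss, and leaves the acetate intact.

**Step 7**
Reactants: 5 and 8
Product: 9, (2E,6E,10E)-13-[(1S,2S)-2-hydroxy-2,6,6-trimethylcyclohexyl]-3,7,11-trimethyl-13-(phenylsulfonyl)trideca-2,6,10-trien-1-yl acetate (C13 epimers)
Conditions: 5, n-BuLi (2.1 equiv), THF/DMPU, −78 °C; then 8, −78 to −40 °C
Reagents that add atoms: none (both partners are reactants)
Why: Julia-type alkylation of the alkoxide/α-sulfonyl dianion with the primary allylic bromide is a clean SN2 reaction that forms C12–C13 with 10E retained; the acetate survives at low temperature, and the new C13 centre is removed in the next step.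

**Step 8**
Reactants: 9
Product: 10, preluffariellolide A, (2E,6E,10E)-13-[(1S,2S)-2-hydroxy-2,6,6-trimethylcyclohexyl]-3,7,11-trimethyltrideca-2,6,10-trien-1-ol
Conditions: 6% Na(Hg), Na2HPO4, MeOH/THF, −20 °C; then K2CO3, MeOH, 23 °C (one pot)
Reagents that add atoms: none
Why: Reductive desulfonylation of the alkyl phenyl sulfone (electron transfer/C–S cleavage) does not touch isolated trisubstituted alkenes, and methanolysis then removes the acetate; neither ring stereocentre is involved.

## Compound list

1 | (S)-(+)-linalool | CC(C)=CCC[C@@](C)(C=C)O | starting material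
2 | (S,E)-3,7-dimethyl-1-(4,4,5,5-tetramethyl-1,3,2-dioxaborolan-2-yl)octa-1,6-dien-3-ol | CC(C)=CCC[C@@](C)(/C=C/B1OC(C)(C)C(C)(C)O1)O | intermediate
3 | (S,E)-3,7-dimethyl-1-(phenylsulfonyl)octa-1,6-dien-3-ol | CC(C)=CCC[C@@](C)(/C=C/S(=O)(=O)c1ccccc1)O | intermediate
4 | (S)-1,3,3-trimethyl-2-[(phenylsulfonyl)methylidene]cyclohexan-1-ol (E/Z) | O=S(=O)(C=C1C(C)(C)CCC[C@]1(C)O)c2ccccc2 | intermediate
5 | (1S,2S)-1,3,3-trimethyl-2-[(phenylsulfonyl)methyl]cyclohexan-1-ol | O=S(=O)(C[C@H]1C(C)(C)CCC[C@]1(C)O)c2ccccc2 | intermediate
6 | (2E,6E)-farnesyl acetate | CC(C)=CCC/C(C)=C/CC/C(C)=C/COC(C)=O | starting material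
7 | (2E,6E,10E)-12-hydroxy-3,7,11-trimethyldodeca-2,6,10-trien-1-yl acetate | OC/C(C)=C/CC/C(C)=C/CC/C(C)=C/COC(C)=O | intermediate
8 | (2E,6E,10E)-12-bromo-3,7,11-trimethyldodeca-2,6,10-trien-1-yl acetate | BrC/C(C)=C/CC/C(C)=C/CC/C(C)=C/COC(C)=O | intermediate
9 | (2E,6E,10E)-13-[(1S,2S)-2-hydroxy-2,6,6-trimethylcyclohexyl]-3,7,11-trimethyl-13-(phenylsulfonyl)trideca-2,6,10-trien-1-yl acetate (C13 epimers) | C/C(=C\COC(C)=O)CC/C=C(\C)CC/C=C(\C)CC(S(=O)(=O)c1ccccc1)[C@H]2C(C)(C)CCC[C@]2(C)O | intermediate
10 | preluffariellolide A | C/C(=C\CO)CC/C=C(\C)CC/C=C(\C)CC[C@H]1C(C)(C)CCC[C@]1(C)O | target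

## Summary

Total steps: 8. Longest linear sequence: 6 (steps 1, 2, 3, 4, 7, 8 from linalool).

Steps most likely to fail, each with a fallback that changes the approach:

1. **Step 3 (proposed new photochemical Co–H cycloisomerisation).** Risks are a slow 6-exo closure at the congested β-carbon and net reduction instead of isomerisation. Fallback (known chemistry): Fe(acac)3/PhSiH3 reductive MHAT Giese cyclisation of 3 to the saturated sulfone as a C2-epimer mixture, then α-selenenylation and selenoxide elimination to regenerate 4 and rejoin at step 4.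
2. **Step 4 (directed hydrogenation of a hindered exocyclic vinyl sulfone).** Risks are low reactivity or erosion of facial control, since the directing face is flanked by the axial methyl of the CMe2 group. Fallback: hydroxyl-directed conjugate hydride delivery through the alkoxyaluminate (LiAlH4 or Red-Al, THF), which also places H cis to OH.
3. **Step 1 (dehydrogenative borylation of a free tertiary allylic alcohol).** Risk is competing hydroboration or low conversion. Fallback: build 3 from (R)-lactic acid by Seebach self-regeneration alkylation (pivalaldehyde acetal, LDA, homoprenyl iodide), DIBAL-H to the α-hydroxy aldehyde, and Horner–Wadsworth–Emmons olefination with diethyl (phenylsulfonyl)methylphosphonate.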